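| setting | dawn | spring | autumn | flask |
|---|---|---|---|---|
| substrate | 0.65 M | 0.98 M | 1.3 M | 1.3 M |
| gas phase | 64 mM (held) | 64 mM (held) | 64 mM (held) | 64 mM (held) |
| free catalyst | 2.9 mM | 2.9 mM | 5.8 mM | 2.9 mM |
| remark | run made earlier | run made earlier | run made earlier |  |
| time |  |  |  | 8.0 d |

| run | time / d | product / % | substrate / % |
|---|---|---|---|
| dawn | 1.04 | 8.1 | 92.6 |
| dawn | 2.08 | 15.2 | 84.5 |
| dawn | 3.00 | 22.1 | 78.1 |
| dawn | 4.00 | 29.4 | 70.9 |
| dawn | 5.00 | 34.7 | 65.1 |
| spring | 0.417 | 3.1 | 96.6 |
| spring | 0.833 | 6.6 | 94.7 |
| spring | 1.25 | 9.0 | 91.1 |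
| spring | 2.50 | 17.9 | 82.4 |
| spring | 5.00 | 33.8 | 65.7 |
| autumn | 0.417 | 3.0 | 97.1 |
| autumn | 1.25 | 12.1 | 88.7 |
| autumn | 2.00 | 18.5 | 81.3 |
| autumn | 3.00 | 27.2 | 72.4 |
| autumn | 5.00 | 41.3 | 58.5 |

(readings scatter by 0.5 percentage points)

- the numbers in the tables scatter with a standard deviation of 0.5 percentage points
- at the start none of the gas phase is in solution

* how much product there is at 8.0 d, in percent of the substrate charged
* the change that raises the amount of product at 8.0 d, in percent of the substrate charged most ("none" if none brings more than 2 percentage points) (Friday's / Saturday's / Sunday's / none)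
* amount of product at 8.0 d, in percent of the substrate charged, after Friday's

- Friday's: doubling the saturation concentration of gas phase, all else as stated
- Saturday's: doubling the amount of free catalyst, all else as stated
- Sunday's: doubling the transfer coefficient of the gas phase, all else as stated

You wanted a quick number, and the early readings won't give it: the first spring reading, 3.1% of product at 0.417 d, carries a scatter of 0.5 percentage points. So replace each curve by its mean. Take minus the logarithm of the fraction of substrate left, divided by the time, a pseudo-first-order constant. At their last readings dawn gives 0.0858 d⁻¹ and spring 0.0840 d⁻¹, from different substrate charges. Their mean, 0.0849 d⁻¹, is the mean fractional rate I carry to your flask, and over 8.0 d it makes 49.3% product.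

The mean has a price at the start. Autumn, at 0.107 d⁻¹, should hold 4.36% at 0.417 d but reads 3.0%, a delay of about 0.128 d, far shorter than 8.0 d. If that delay is the gas dissolving, I expect little from Sunday's. Dawn and spring differ by 0.00180 d⁻¹ across their substrate charges, so I lay autumn's higher constant to its doubled catalyst; that reads as rate going with catalyst to the power 0.336, and Saturday's gives 57.5%. No run varies the gas, so I assume the rate follows saturation, and Friday's then gives 74.3%.

Your forecast says 46% for the flask, Friday's as the best change and 74% after it, on “gas transfer partly limiting the rate”. My first number is higher, by 3.3 points.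

The flask gives 47.9%. Friday's brings 74.0%, a gain of 26 points, more than Saturday's 11 points or Sunday's 2.7 points.

    gas phase ⇌ dissolved gas, rate k1*(csat - [dissolved gas]) (kL = 0.371 h⁻¹)
    substrate + dissolved gas + free catalyst → free catalyst + product (k = 258 M⁻² h⁻¹)
    2 free catalyst ⇌ resting dimer, settled at all times (K = 22600 M⁻¹)
    2 free catalyst → spent catalyst (k = 2.03 M⁻¹ h⁻¹)

The flask's own mean fractional rate is 0.0814 d⁻¹, slower than the 0.0849 d⁻¹ I carried. Now take the neighbour charged with 0.0049 M of free catalyst. The carried rate, scaled by the catalyst power, becomes 0.101 d⁻¹, which makes 55.4% product at 8.0 d. That neighbour gives 56.4%, with 43.6% of its substrate left and 92.0% of its catalyst charge in the resting dimer, the resting state.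

All runs are simulated for substances that don't exist; scatter was added.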